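4 questions stood before me, and I wanted one number to answer them.

- part of the electrophile that has reacted at the end, elm
- part of the electrophile that has reacted at the end, oak
- part of the electrophile that has reacted at the end, larch
- what raising the concentration of free base from its lowest to its highest value here does to the part of the electrophile that has reacted (changes below 5 percentage points count as none) (it rises / no change / it falls)

common to all: electrophile 0.20 M
- autumn: free base 0.29 M; solid nucleophile 0.60 M; run made earlier
- noon: free base 0.72 M; solid nucleophile 0.60 M; run made earlier
- elm: free base 0.160 M; solid nucleophile 0.600 M; time 6.0 h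
- oak: free base 0.320 M; solid nucleophile 0.600 M; time 6.0 h
- larch: free base 0.640 M; solid nucleophile 0.600 M; time 6.0 h

| run | time / h | electrophile / % | target / % |
|---|---|---|---|
| autumn | 0.833 | 90 | 10 |
| autumn | 1.50 | 71 | 14 |
| autumn | 2.50 | 54 | 20 |
| autumn | 3.00 | 44 | 18 |
| autumn | 4.00 | 33 | 22 |
| noon | 0.833 | 84 | 8 |
| noon | 1.50 | 70 | 10 |
| noon | 2.50 | 52 | 19 |
| noon | 3.00 | 44 | 19 |
| noon | 4.00 | 31 | 21 |

(standard deviation of a reading: 2 percentage points)

- a species is counted by the electrophile in it: one side product counts as two
- given per volume of solution although it is solid: solid nucleophile
- the earlier runs were read with a standard deviation of 2 percentage points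
- reactions considered so far: electrophile + nucleophile -> acid set free + target; nucleophile + acid set free <-> protonated nucleophile; acid set free + free base <-> salt of the base; electrophile + target -> side product; solid nucleophile <-> nucleophile
- at the start none of the solid nucleophile is in solution

I took logarithms of the electrophile left, between the first and last readings. The autumn run, with free base at 0.29 M, fell at 0.138 h⁻¹, and the noon run, at 0.72 M, fell at 0.137 h⁻¹. So I kept the mean, 0.137 h⁻¹, as the decade slope: the powers of ten of electrophile lost per hour. It treats the fall as pseudo-first-order, and as a reading it carries the scatter of 2 percentage points.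

The last readings of electrophile averaged 32.0%. The remaining 2.00 h are worth 0.274 decades, which leaves 17.0%, so 83.0% would have reacted.

But the free base in elm lies below that of both runs, so I counted acid. Each target formed sets acid free, and a side product, counted as two electrophiles, has come through one target. Taking target at the 21.5% of the last readings, I estimated 0.104 M of acid, less than the 0.160 M of free base charged in elm. So I expected equal answers.

The forecast gave 83%, 83%, 83% and no change, saying “all three runs should match”.

The flasks gave 85.3%, 85.3% and 85.3%, so raising the free base brought no change. In elm at 6.00 h the salt of the base stood at 0.110 M, with 31.3% of the free base still free. Between my 17.0% and the 14.7% left in oak lie 0.0632 decades, which my slope spends in 0.461 h.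

    electrophile + nucleophile → acid set free + target (k = 0.200 M⁻¹ min⁻¹)
    nucleophile + acid set free ⇌ protonated nucleophile, settled at all times (K = 1600 M⁻¹)
    acid set free + free base ⇌ salt of the base, settled at all times (K = 5.70 × 10⁵ M⁻¹)
    electrophile + target → side product (k = 0.0580 M⁻¹ min⁻¹)
    solid nucleophile ⇌ nucleophile, rate k5*(cs5 - [nucleophile]) while solid is left; crystals form when [nucleophile] > cs5 (solubility = 20.0 mM, k = 0.0960 min⁻¹)

The second flask is oak read at 2.5 h. Counted back from 4.00 h, the slope gives 51.4% of the electrophile left, and the computed flask held 53.4%.

The numbers in the tables are simulated on assumed constants; noise was put on by code.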